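## Retrosynthetic overview
1. The carboxylic acid comes from late allylic C–H oxidation of the terminal E-methyl group of the C30 trienone. These C–O bonds are made last.
2. C11–C12 is disconnected to a bicyclic primary C11 iodide and (2E,6E)-farnesyl acetate, which brings in the two internal E-alkenes.
3. Key disconnection, C8–O: water opens a β-face C8/C9/C11 cyclopropane at C8 with inversion while iodine takes C11. The cyclopropane comes from a C8=C9 alkene.
4. Ring B is the carvone ring and is present from the start. Ring A is formed second, by radical closure from C4 (isopropenyl) onto C3 (nitrile). The three-membered ring is temporary.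
5. The quaternary C10 centre and the cis C5/C10 relation come from allylation and then methylation of (S)-carvone.

Assumption: the SMILES is taken literally and decodes as (5S,8R,9R,10S), with H-5 and CH3-10 on the same face (cis-fused decalin), so trans-fused labdane chiral-pool materials do not fit; polypodane numbering is used and β means the face of CH3-10.

## Route

Step 1
Reactants: 1 (S)-(+)-carvone
Product: 3 (5S,6R)-6-allylcarvone, via carvone lithium dienolate 2 (not isolated)
Conditions: LiN(i-Pr)2 (1.05 equiv), THF, -78 °C; allyl bromide, -78 °C to 0 °C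
Reagents that add atoms: allyl bromide C=CCBr
Why: Kinetic α'-deprotonation gives the cross-conjugated dienolate, which the reactive allylic bromide alkylates on carbon (enolate alkylation); the new C10 centre (allyl trans to isopropenyl) is erased again in step 2.

Step 2
Reactants: 3 (5S,6R)-6-allylcarvone
Product: 5 (5R,6S)-6-allyl-6-methylcarvone, via allylcarvone lithium dienolate 4 (not isolated)
Conditions: LiN(i-Pr)2 (1.1 equiv), THF, -78 °C; MeI, -78 °C to rt
Reagents that add atoms: iodomethane CI
Why: In this second enolate alkylation iodomethane attacks dienolate 4 on the face opposite the C5 isopropenyl group, so CH3-10 ends trans to isopropenyl (cis to H-5), which sets the quaternary C10 centre and fixes the later cis ring fusion.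

Step 3
Reactants: 5 (5R,6S)-6-allyl-6-methylcarvone
Product: 6 (5R,6S)-6-methyl-6-(3-oxopropyl)carvone
Conditions: PdCl2(PhCN)2 (12 mol%), CuCl2·2H2O (12 mol%), AgNO2 (6 mol%), O2 (1 atm), t-BuOH/MeNO2 15:1, rt
Reagents that add atoms: dioxygen O=O
Why: The nitrite-modified aldehyde-selective (anti-Markovnikov) Wacker oxidation works best on allyl groups attached to quaternary carbons and leaves the 1,1-disubstituted and trisubstituted alkenes and both stereocentres untouched.

Step 4
Reactants: 6 (5R,6S)-6-methyl-6-(3-oxopropyl)carvone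
Product: 7 (5R,6S)-6-(2-cyanoethyl)-6-methylcarvone
Conditions: I2 (1.1 equiv), 28% aq. NH3, THF, rt
Reagents that add atoms: ammonia N
Why: The iodine–ammonia oxidation of an aldehyde to a nitrile (aldimine, N-iodination, loss of HI) is mild enough for the hindered enone and the alkenes.

Step 5
Reactants: 7 (5R,6S)-6-(2-cyanoethyl)-6-methylcarvone
Product: 9 C9 enol triflate (C8=C9), via lithium enolate 8 (not isolated)
Conditions: LiBH(s-Bu)3 (1.05 equiv), THF, -78 °C; N-(5-chloro-2-pyridyl)bis(trifluoromethanesulfonimide), -78 °C to 0 °C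
Reagents that add atoms: N-(5-chloro-2-pyridyl)bis(trifluoromethanesulfonimide) FC(F)(F)S(=O)(=O)N(c1ccc(Cl)cn1)S(=O)(=O)C(F)(F)F
Why: Conjugate (1,4) hydride reduction at unhindered C7 gives the only possible enolate (C10 is quaternary), which is trapped on oxygen as the enol triflate while the nitrile survives at low temperature.

Step 6
Reactants: 9 C9 enol triflate (C8=C9)
Product: 10 3-[(1R,6R)-1,3-dimethyl-6-(prop-1-en-2-yl)cyclohex-2-en-1-yl]propanenitrile
Conditions: Pd(OAc)2 (5 mol%), PPh3 (10 mol%), HCO2H, Et3N, DMF, 60 °C
Reagents that add atoms: none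
Why: Palladium-catalysed formate hydrogenolysis of an enol triflate (oxidative addition, formate decarboxylation, reductive elimination) replaces OTf by H and leaves the trisubstituted C8=C9 alkene where the cyclopropane is needed.

Step 7
Reactants: 10 3-[(1R,6R)-1,3-dimethyl-6-(prop-1-en-2-yl)cyclohex-2-en-1-yl]propanenitrile
Product: 12 cis-fused octalinone (5β-H; 10β-CH3; C8=C9), via ring A ketimine 11 (not isolated)
Conditions: Fe(acac)3 (0.5 equiv), PhSiH3 (3 equiv), EtOH, 60 °C; then 1 M HCl, THF, rt
Reagents that add atoms: water O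
Why: Hydrogen-atom transfer from an iron hydride (Mukaiyama-type HAT) to the more accessible 1,1-disubstituted alkene gives the tertiary C4 radical, which closes ring A by 6-exo-dig addition to the cis-disposed nitrile (HAT alkene–nitrile cyclisation) before hydrolysis to the α-quaternary ketone; the cis fusion follows from C5 and C10 already in place.

Step 8
Reactants: 12 cis-fused octalinone (5β-H; 10β-CH3; C8=C9)
Product: 13 8β,9β-methano ketone (cyclopropane CH2 = C11 on the β face; H-9 α)
Conditions: Et2Zn (5 equiv), CH2I2 (10 equiv), ClCH2CH2Cl, 0 °C to 40 °C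
Reagents that add atoms: diiodomethane ICI
Why: Simmons–Smith (Furukawa) cyclopropanation is a stereospecific syn addition, and the carbenoid should take the convex β face (side of CH3-10 and H-5) because pseudo-axial C1 and the folded ring A block the α face, which places C11 β and H-9 α.

Step 9
Reactants: 13 8β,9β-methano ketone (cyclopropane CH2 = C11 on the β face; H-9 α)
Product: 14 11-iodo-8α-hydroxy ketone (5β-H; 8β-CH3; 9α-H; 10β-CH3)
Conditions: N-iodosuccinimide (1.3 equiv), Ph3P=S (10 mol%), H2O (20 equiv), (CF3)2CHOH/CH2Cl2 1:4, -20 °C, dark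
Reagents that add atoms: N-iodosuccinimide O=C1CCC(=O)N1I; water O
Why: Proposed new method: Lewis-base-activated iodenium (Ph3P=S–I+ from N-iodosuccinimide) attacks the least substituted and only unhindered cyclopropane carbon C11 while positive charge builds at tertiary C8, and water, held by the hexafluoroisopropanol hydrogen-bond network, enters C8 from the α face anti to the breaking C8–C11 bond (SN2-like, trans-diaxial opening as in the Fürst–Plattner rule), so the C8–O bond forms with inversion (8α-OH, 8β-CH3), H-9 stays α and C11 is released as a primary iodide; the closest known reaction types are the oxymercuration of cyclopropanes and Lewis-base-catalysed halocyclisations of cyclopropanes by tethered nucleophiles, whereas an intermolecular iodohydroxylation of an unactivated, fused, trialkyl-substituted cyclopropane has not been shown.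

Step 10
Reactants: 14 11-iodo-8α-hydroxy ketone (5β-H; 8β-CH3; 9α-H; 10β-CH3); 15 (2E,6E)-farnesyl acetate
Product: 16 (5S,8R,9R,10S)-8-hydroxypolypoda-13E,17E,21-trien-3-one
Conditions: NiCl2(dme) (10 mol%), 4,4',4''-tri-tert-butyl-2,2':6',2''-terpyridine (10 mol%), Zn (2 equiv), THF/N-ethylpyrrolidinone, 40 °C
Reagents that add atoms: none
Why: In this nickel-catalysed reductive cross-electrophile coupling of a primary alkyl iodide with an allylic acetate, the C11 radical is captured at the unsubstituted terminus of the allylnickel species, so the linear product forms with the E-alkene intact, and the ketone and free tertiary alcohol are tolerated.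

Step 11
Reactants: 16 (5S,8R,9R,10S)-8-hydroxypolypoda-13E,17E,21-trien-3-one
Product: 18 terminal (E)-enal, via terminal allylic alcohol 17 (not isolated)
Conditions: SeO2 (0.3 equiv), t-BuOOH (2 equiv), salicylic acid (0.1 equiv), CH2Cl2, 0 °C to rt; filter, then MnO2 (20 equiv), CH2Cl2, rt
Reagents that add atoms: tert-butyl hydroperoxide CC(C)(C)OO
Why: The SeO2/t-BuOOH allylic oxidation (ene reaction then [2,3]-sigmatropic shift) prefers the E-methyl group of the terminal, least hindered trisubstituted alkene, and MnO2 takes alcohol 17 on to the E-enal without touching the tertiary alcohol or the ketone.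

Step 12
Reactants: 18 terminal (E)-enal
Product: 19 myrrhanone B as drawn (5S,8R,9R,10S)
Conditions: NaClO2, NaH2PO4, 2-methyl-2-butene, t-BuOH/H2O, 0 °C to rt
Reagents that add atoms: sodium chlorite [Na+].[O-]Cl=O
Why: The Pinnick–Lindgren oxidation converts the enal to the acid without alkene isomerisation, and the scavenger removes hypochlorous acid before it can reach the chain alkenes.

## Compound list
1 | (S)-(+)-carvone | O=C1C[C@@H](C(C)=C)CC=C1C | starting material
2 | carvone lithium dienolate | [Li+].[O-]C1=C[C@@H](C(C)=C)CC=C1C | intermediate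
3 | (5S,6R)-6-allylcarvone (allyl trans to isopropenyl) | O=C1[C@H](CC=C)[C@@H](C(C)=C)CC=C1C | intermediate
4 | allylcarvone lithium dienolate | [Li+].[O-]C1=C(CC=C)[C@@H](C(C)=C)CC=C1C | intermediate
5 | (5R,6S)-6-allyl-6-methylcarvone (CH3 trans to isopropenyl) | O=C1[C@@](C)(CC=C)[C@@H](C(C)=C)CC=C1C | intermediate
6 | (5R,6S)-6-methyl-6-(3-oxopropyl)carvone | O=C1[C@@](C)(CCC=O)[C@@H](C(C)=C)CC=C1C | intermediate
7 | (5R,6S)-6-(2-cyanoethyl)-6-methylcarvone | O=C1[C@@](C)(CCC#N)[C@@H](C(C)=C)CC=C1C | intermediate
8 | lithium enolate from 1,4-reduction of 7 | [Li+].CC1=C([O-])[C@@](C)(CCC#N)[C@@H](C(C)=C)CC1 | intermediate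
9 | 6-(2-cyanoethyl)-2,6-dimethyl-5-(prop-1-en-2-yl)cyclohex-1-en-1-yl triflate (CH3-6 trans to isopropenyl) | CC1=C(OS(=O)(=O)C(F)(F)F)[C@@](C)(CCC#N)[C@@H](C(C)=C)CC1 | intermediate
10 | 3-[(1R,6R)-1,3-dimethyl-6-(prop-1-en-2-yl)cyclohex-2-en-1-yl]propanenitrile | CC1=C[C@@](C)(CCC#N)[C@@H](C(C)=C)CC1 | intermediate
11 | ring A ketimine (C3=NH) | CC1=C[C@@]2(C)CCC(=N)C(C)(C)[C@H]2CC1 | intermediate
12 | cis-fused 1,1,4a,6-tetramethyl-3,4,4a,7,8,8a-hexahydronaphthalen-2(1H)-one (4a-CH3 and 8a-H both β) | CC1=C[C@@]2(C)CCC(=O)C(C)(C)[C@H]2CC1 | intermediate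
13 | 8β,9β-methano ketone (C11 bridges C8 and C9 on the β face; H-9 α) | C[C@@]12C[C@@H]1[C@@]3(C)CCC(=O)C(C)(C)[C@H]3CC2 | intermediate
14 | 11-iodo-8α-hydroxy ketone (5β-H, 8β-CH3, 9α-H, 10β-CH3) | IC[C@@H]1[C@@]2(C)CCC(=O)C(C)(C)[C@H]2CC[C@@]1(C)O | intermediate
15 | (2E,6E)-farnesyl acetate | CC(C)=CCC/C(C)=C/CC/C(C)=C/COC(C)=O | starting material
16 | (5S,8R,9R,10S)-8-hydroxypolypoda-13E,17E,21-trien-3-one | CC(C)=CCC/C(C)=C/CC/C(C)=C/CC[C@@H]1[C@@]2(C)CCC(=O)C(C)(C)[C@H]2CC[C@@]1(C)O | intermediate
17 | terminal (E)-allylic alcohol of 16 | C/C(=C\CC/C(C)=C/CC[C@@H]1[C@@]2(C)CCC(=O)C(C)(C)[C@H]2CC[C@@]1(C)O)CC/C=C(\C)CO | intermediate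
18 | terminal (E)-enal | C/C(=C\CC/C(C)=C/CC[C@@H]1[C@@]2(C)CCC(=O)C(C)(C)[C@H]2CC[C@@]1(C)O)CC/C=C(\C)C=O | intermediate
19 | myrrhanone B as drawn | C/C(=C\CC/C(C)=C/CC[C@@H]1[C@@]2(C)CCC(=O)C(C)(C)[C@H]2CC[C@@]1(C)O)CC/C=C(\C)C(=O)O | target

Total step count: 12.
Longest linear sequence: 12 steps, from (S)-carvone.

## Steps most likely to fail

**Step 9 (the proposed new step).** Proton loss from C8 or iodination next to the ketone may win over capture by water. The fallback sets out from 13 and uses known chemistry. Hg(OCOCF3)2 in THF/H2O carries out the established oxymercuration of a cyclopropane: the metal goes to the least substituted carbon and water enters the tertiary carbon with inversion. This gives the C11 organomercury trifluoroacetate F3. Iododemercuration with I2 in CH2Cl2 then comes back to the route at 14.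

**Step 10.** The iodide is strongly β-branched and carries a γ-hydroxyl group, so radical capture by nickel may be slow and reduction or allyl dimerisation may dominate. The fallback sets out from 14 and 15 and replaces the radical coupling by a polar carbanion alkylation.
- Pd(PPh3)4 and PhSO2Na convert 15 into (2E,6E)-farnesyl phenyl sulfone F4.
- The lithio anion of F4 (n-BuLi, THF/HMPA, -78 °C to 0 °C) is too weakly basic to enolise the ketone. It displaces the iodide of 14 to give the C12 phenyl sulfone F5, an epimer mixture at C12 that is cleared next.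
- Sodium amalgam (Na/Hg) with Na2HPO4 in MeOH at -20 °C removes the sulfone and comes back at 16.

**Step 7.** The 6-exo-dig addition to the nitrile is slow, so the C4 radical may simply be reduced. The fallback sets out from 10.
- i-Bu2AlH (toluene, -78 °C, then aqueous acid) gives the aldehyde F1.
- The same Fe(acac)3/PhSiH3 conditions close ring A on the much faster C=O acceptor (HAT-initiated alkene–carbonyl radical cyclisation). This gives the secondary alcohol F2, drawn as the 3β epimer, though either epimer serves.
- Dess–Martin oxidation comes back to the route at 12.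

## Further compounds
F1 | step 7 | 3-[(1R,6R)-1,3-dimethyl-6-(prop-1-en-2-yl)cyclohex-2-en-1-yl]propanal | CC1=C[C@@](C)(CCC=O)[C@@H](C(C)=C)CC1
F2 | step 7 | 3β-alcohol corresponding to ketone 12 | CC1=C[C@@]2(C)CC[C@H](O)C(C)(C)[C@H]2CC1
F3 | step 9 | C11 organomercury trifluoroacetate of the 8α-hydroxy ketone | O=C(O[Hg]C[C@@H]1[C@@]2(C)CCC(=O)C(C)(C)[C@H]2CC[C@@]1(C)O)C(F)(F)F
F4 | step 10 | (2E,6E)-farnesyl phenyl sulfone | CC(C)=CCC/C(C)=C/CC/C(C)=C/CS(=O)(=O)c1ccccc1
F5 | step 10 | 12-phenylsulfonyl derivative of 16 (C12 epimers) | CC(C)=CCC/C(C)=C/CC/C(C)=C/C(C[C@@H]1[C@@]2(C)CCC(=O)C(C)(C)[C@H]2CC[C@@]1(C)O)S(=O)(=O)c1ccccc1
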